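At the 80 min reading you want the target in dusk and summer.

common to all: substrate 0.11 M
- teal: partner 1.1 equiv; second reagent 1 equiv; third reagent 1.5 equiv; protic impurity 0.033 M; run made earlier
- green: partner 1.1 equiv; second reagent 1.7 equiv; third reagent 1.5 equiv; protic impurity 0.033 M; run made earlier
- red: partner 3 equiv; second reagent 1.1 equiv; third reagent 1.5 equiv; protic impurity 0.033 M; run made earlier
- dusk: partner 4.40 equiv; second reagent 0.740 equiv; third reagent 1.50 equiv; protic impurity 0.0330 M; time 80 min
- summer: partner 1.10 equiv; second reagent 1.10 equiv; third reagent 1.50 equiv; protic impurity 0.0330 M; time 80 min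

- teal (time / min: target / %): 5.00: 1; 8.00: 0; 12.0: 0; 20.0: 5; 30.0: 6; 60.0: 12
- green (time / min: target / %): 4.00: 0; 10.0: 1; 20.0: 5; 30.0: 9; 40.0: 8; 60.0: 16
- red (time / min: target / %): 5.00: 0; 8.00: 1; 15.0: 3; 30.0: 10; 60.0: 24

(scatter of a reading: 1.5 percentage points)



- which one finishes higher in amount of target, in percent of the substrate charged ("neither" within 2 percentage points) (dusk / summer / neither)
- amount of target at the end, in percent of the substrate charged, dusk
- amount of target at the end, in percent of the substrate charged, summer

My own reckoning assumes that the substrate is consumed early, shared between partner and second reagent in proportion to their charges (a selectivity factor of one). The target then grows from the share that went with partner, fed by the second reagent still present. So, in equivalents, let φ = partner/(partner + second reagent), and define the drive G = φ × (second reagent − 1 + φ). Summer has G = 0.300 and dusk 0.510. Teal, green and red have G = 0.274, 0.429 and 0.609. Their 60.0 min readings divided by G give 43.7%, 37.3% and 39.4%, with a mean of 40.1%. Taking that mean and stretching it in proportion to time, I expect 27.3% for dusk and 16.1% for summer.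

The forecast says dusk finishes higher, with 31% for dusk and 18% for summer, on the grounds that “more partner helps, but less second reagent hurts”. For dusk, my figure is lower than the forecast's.

The flask gives 23.6% for dusk and 17.4% for summer, so dusk finishes higher.

    second reagent + intermediate A → intermediate B (k = 0.230 M⁻¹ min⁻¹)
    target ⇌ isomer of the product (K = 2.20, k = 0.00310 min⁻¹)
    third reagent + protic impurity → quenched reagent (k = 0.260 M⁻¹ min⁻¹)
    substrate + second reagent → side product (k = 3.10 M⁻¹ min⁻¹)
    third reagent + intermediate B ⇌ target (K = 270 M⁻¹, k = 0.170 M⁻¹ min⁻¹)
    substrate + partner → intermediate A (k = 4.00 M⁻¹ min⁻¹)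

One part of dusk's lead is its larger charge of partner: with that difference from summer taken away, dusk stands at 13.0% instead of 23.6%. With the difference in second reagent taken away instead, dusk reaches 30.2%, and its G goes from 0.510 to 0.720, against 0.300 for summer. The neighbour flask, summer with 0.280 equiv of second reagent, has G = 0.0615, which gives 3.29%. That flask holds 74.2% as intermediate A and 4.67% as target.

The runs were generated by integration with constants of no real substance, and the scatter is random.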